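The data are calculated with made-up constants, noise included.

Adding the isomer and target columns of a run is the easy step, and the meeting began there, with these flasks and readings before it.

| setting | north-east | south | north-west | zeta | alpha | beta | theta |
|---|---|---|---|---|---|---|---|
| starting material | 16 mM | 11 mM | 24 mM | 16 mM (in portions, 5, over 25 min) | 16 mM (fed, over 25 min) | 16 mM | 16 mM |
| coupling partner | 32 mM | 32 mM | 32 mM | 32.0 mM | 32.0 mM | 32.0 mM | 32.0 mM (fed, over 25 min) |
| remark | run made earlier | run made earlier | run made earlier | first portion at the start, last at 25 min | all else is in the flask from the start; the feed brings no volume worth counting | everything together at the start | all else is in the flask from the start; the feed brings no volume worth counting |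
| time |  |  |  | 30 min | 30 min | 30 min | 30 min |

- north-east (time / min: isomer of the product / %, target / %): 1.33: 18, 26; 2.50: 29, 21; 5.00: 37, 18; 10.0: 33, 16; 20.0: 38, 18
- south (time / min: isomer of the product / %, target / %): 2.50: 32, 21; 8.00: 37, 18; 15.0: 37, 16; 20.0: 36, 18; 30.0: 33, 16
- north-west (time / min: isomer of the product / %, target / %): 6.00: 34, 15; 12.0: 32, 13; 20.0: 35, 15; 25.0: 34, 17; 30.0: 33, 18

(each reading ± 1.5 percentage points)

- the numbers in the tables scatter with a standard deviation of 1.5 percentage points
- on the list of suspects stand: starting material + coupling partner -> target; starting material -> side product; target <-> isomer of the product; coupling partner -> decomposed reagent

- which flask leads in amount of isomer of the product, in percent of the starting material charged ("all alike" within 1.5 percentage points) (zeta / alpha / beta / theta / all alike)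
- how much isomer of the product is there at the end, in percent of the starting material charged: zeta
- how much isomer of the product is there at the end, in percent of the starting material charged: alpha
- how much isomer of the product is there at the end, in percent of the starting material charged: beta
- how much isomer of the product is there at the end, in percent of the starting material charged: theta

The first speaker reported that in the north-east run, whose recipe is also beta's, the sum from 5.00 min onward averages 53.3 % as a reading, and she counted the remainder as starting material lost to side product. She argued that coupling and loss draw on the same starting material, so that dividing one rate by the other removes time as long as c(coupling partner) holds still; coupled over lost is then 1.14, a selectivity factor averaged over the whole run and over whatever partner the starting material met, which no reading shows. Divided by the charge, above which c(coupling partner) does not stand in that run, it gives 0.0357 mM⁻¹, the coupling ratio, meaning coupled over lost starting material per mM of c(coupling partner) met, and she called this figure a floor, the partner met on average being no more than the charge.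

A second speaker said that beta repeats the north-east run, so he put its isomer at the reading 36.0 %, which is 67.5 % of the sum.

A third speaker took theta, where partner arrives at 1.28 mM min⁻¹. The first north-east reading gives starting material a lifetime by its loss step of about 1.64 min, so it meets about 2.09 mM of partner, and the coupling ratio then gives theta 4.69 % isomer.

For zeta and alpha the meeting recorded that no reading shows c(coupling partner), so it expected near 36.0 % if the partner lasts through 25 min, and less, towards the theta figure, if the suspected decomposition is quick.

The forecast gave 35 % for zeta, 35 % for alpha, 36 % for beta and 5 % for theta, with all alike as the leader, holding that “feeding starting material changes nothing”.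

The flasks end at 8.07 % for zeta, 3.33 % for alpha, 35.4 % for beta and 5.16 % for theta, so beta leads.

    starting material + coupling partner → target (k = 0.520 L mol⁻¹ s⁻¹)
    starting material → side product (k = 0.00670 s⁻¹)
    target ⇌ isomer of the product (K = 2.20, k = 0.0150 s⁻¹)
    coupling partner → decomposed reagent (k = 0.0100 s⁻¹)

Read backwards, the coupling ratio, being a floor, says that starting material in alpha met on average no more than about 1.45 mM of partner, against 32.0 mM charged. The comparison that counts is the half-life of the coupling partner by decomposition alone, 1.2 min in beta, against the 25 min feed, 21.6 half-lives, and at 15.0 min alpha holds 0.00703 % of its partner charge. In the neighbour of beta with 80 mM of partner, the coupling ratio, taken as a floor, gives 50.0 % isomer, and that flask ends at 54.9 %.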